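Amber and violet differ in catalyst loading, with the other charges equal, so I try the bench rule first: rate goes with loading. Violet carries 1.52 times amber's loading, so violet at 20.0 s should look like amber at 30.4 s. But amber at 50.0 s still holds 16% left-handed substrate, more than violet's 9%, and the scatter is 1.5 percentage points. The rule breaks here, and a ratio shows the border: c(impurity) over catalyst charged is 80.0% in amber, 52.6% in violet and 40.0% in the flask. That is far from small, so I suppose the impurity acts as a stoichiometric poison, taking catalyst one for one.

| setting | amber | violet | flask |
|---|---|---|---|
| left-handed substrate | 0.10 M | 0.10 M | 0.10 M |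
| right-handed substrate | 0.10 M | 0.10 M | 0.10 M |
| coupling partner | 1.2 equiv | 1.2 equiv | 1.20 equiv |
| free catalyst | 0.025 mol% | 0.038 mol% | 0.05 mol% |
| impurity | 20 µM | 20 µM | 20 µM |
| remark | run made earlier | run made earlier |  |
| time |  |  | 2.0 min |

| run | time / s | left-handed substrate / % | right-handed substrate / % | left-handed product / % |
|---|---|---|---|---|
| amber | 10.0 | 27 | 52 | 21 |
| amber | 25.0 | 21 | 50 | 29 |
| amber | 50.0 | 16 | 47 | 36 |
| amber | 80.0 | 9 | 50 | 36 |
| violet | 20.0 | 9 | 47 | 40 |
| violet | 40.0 | 5 | 51 | 45 |
| violet | 50.0 | 6 | 48 | 45 |
| violet | 80.0 | 2 | 49 | 47 |

(each reading ± 1.5 percentage points)

- free catalyst is single-handed; left-handed substrate and right-handed substrate are mirror images of each other, charged as a racemate, each of them at the stated concentration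
- the analysis behind the earlier runs scatters by 1.5 percentage points, standard deviation
- an excess is the difference of the two amounts in percent of their sum
- an excess is below zero if the other one leads

- part of the left-handed substrate and right-handed substrate charged together that has reacted at 2.0 min
- excess of left-handed product over right-handed product in the product at 2.0 min
- excess of right-handed substrate over left-handed substrate among what is left of the two at 2.0 min

The flask then has 30.0 µM of working catalyst, the catalyst charged minus c(impurity), against 5.00 µM in amber and 18.0 µM in violet. Equal left-handed substrate should come at equal working catalyst times time. Violet's 20.0 s maps onto amber at 72.0 s, and amber's reading at 80.0 s is 9%, matching violet's 9%. The flask's 2.0 min maps onto violet at 200 s, beyond violet's last reading at 80.0 s, where 2% left-handed substrate remains and about half of the charge has reacted. So I commit to less left-handed substrate than that in the flask, and to a conversion a little higher.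

The forecast, finding that “both runs then fall on one curve”, gives conversion 52.2%, product excess 91% and substrate excess 99.2%. The flask gives 53.2%, 86.2% and 98.1%.

    coupling partner + free catalyst + left-handed substrate → free catalyst + left-handed product (k = 74000 M⁻² s⁻¹)
    coupling partner + free catalyst + right-handed substrate → free catalyst + right-handed product (k = 1200 M⁻² s⁻¹)
    free catalyst + impurity → spent catalyst A (k = 52000 M⁻¹ s⁻¹)
    coupling partner + free catalyst → spent catalyst B (k = 0.0500 M⁻¹ s⁻¹)
    coupling partner → decomposed reagent (k = 0.00280 s⁻¹)

Violet's 20.0 s maps onto 12.0 s in the flask, and at 0.200 min the flask holds 10.1% left-handed substrate. Working catalyst was reckoned at 60.0% of the charge: the catalyst that the impurity did not take, free catalyst plus spent catalyst B, makes 60.0% in the flask at 2.00 min, and 60.0% in the neighbour flask with 4.80 equiv coupling partner, where spent catalyst A again stands at 40.0%. The flask's product excess stands at 86.2% partly because the coupling partner runs short, down to 6.1% of its charge at 2.00 min; with c(coupling partner) held at its charge, the excess at 2.0 min is 52.7%.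

The runs are calculated with made-up constants, and the scatter is random.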